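1.26 charges of substrate is what the ash flask would get through in 3.0 min at the pace of its last reading.

| setting | ash | larch | eta | alpha | beta |
|---|---|---|---|---|---|
| substrate | 5 mM | 5 mM | 5.0 mM | 5.0 mM | 5.0 mM |
| gas | 0.47 mM (held) | 0.47 mM (held) | 0.47 mM (held) | 0.47 mM (held) | 0.47 mM (held) |
| initiator | 0.057 mM | 0.27 mM | 0.050 mM | 0.10 mM | 0.20 mM |
| remark | run made earlier | run made earlier |  |  |  |
| time |  |  | 3.0 min | 3.0 min | 3.0 min |

| run | time / s | product / % | substrate / % |
|---|---|---|---|
| ash | 12.0 | 8 | 93 |
| ash | 30.0 | 20 | 80 |
| ash | 60.0 | 42 | 58 |
| ash | 90.0 | 63 | 38 |
| larch | 25.0 | 20 | 81 |
| larch | 50.0 | 43 | 53 |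
| larch | 60.0 | 52 | 51 |
| larch | 90.0 | 78 | 24 |

(readings scatter by 2 percentage points)

1. [product] at the end for eta, alpha, beta, in this order
2. how that number moves from the first to the last of them (falls all the way / hardly changes / rises, then falls / rises all the way / falls, then rises)

- at the start none of the gas is in solution
- "hardly changes" means that all values lie within two and a half points (for a concentration: within two and a half percent of the largest)

What is that number? It is the turnover count: the share of the charge turned into product at a reading, multiplied by the asked time and divided by the time of that reading. Above 1, the substrate ends before the asked time, provided the pace lasts.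

Does the initiator move it much? The larch flask, with c(initiator) 0.27 mM, counts 1.56. So 4.74 times the initiator of ash gives 1.24 times the count, a reading of order 0.137.

And eta, whose initiator charge of 0.050 mM lies below that of both earlier runs? Carrying that order from ash, I reckon 1.24 for eta and 1.50 for beta, so both stand above 1.

But does the pace last? That is the weak spot. The larch readings still lie on their line at 90.0 s, with 24% of its substrate left, and neither earlier run has a reading later than that. So look at the margin: by my reckoning, at this pace eta needs 2.42 min, which leaves 34.8 s to spare. In both earlier runs the readings of product and substrate add up to about the charge, and my counts stand above 1, so I expect about 5.0 mM of product in each of the new flasks.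

The forecast gives 4.95 mM, 5 mM and 5 mM, and says the row hardly changes, with one proviso: “unless the chain dies late”.

The flasks give 5.00 mM, 5.00 mM and 5.00 mM, and the row hardly changes.

    initiator → 2 initiating radical (k = 4.30 × 10⁻⁵ /s)
    substrate + initiating radical → capped initiator + first chain carrier (k = 2.90 × 10⁷ /M/s)
    partner + first chain carrier → product + second chain carrier (k = 3.10 × 10⁷ /M/s)
    substrate + second chain carrier → by-product + first chain carrier (k = 1.60 × 10⁷ /M/s)
    2 first chain carrier → ended chains (k = 8.00 × 10⁷ /M/s)
    gas ⇌ partner, rate k6*(csat - [partner]) (kL = 0.130 /s)

At 1.50 min the eta flask holds 58.4% product, which counts 1.17, and the beta flask holds 76.3%, which counts 1.53. In eta at 3.00 min, the half-life of the initiator by its own breakdown is 4.5 h, which is 90.0 times the asked time, and at that moment substrate, the limiting reagent, stands at 0% while 99.2% of the charged initiator is still there, unbound.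

The numbers in the tables stem from a simulated flask with constants of no real substance; scatter was added.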